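**Retrosynthetic overview**
1. Target 16 ⇒ ring enyne 11 + 2‑iodo‑1,4‑diene 15: the C(sp)–C(sp2) bond joining ring fragment and side chain is made last, by a visible‑light copper‑acetylide coupling.
2. 15 ⇒ alkenyl boronate 12 + 2,3‑dibromopropene 13 (allyl–alkenyl Suzuki coupling, then Br→I exchange).
3. 11 ⇒ cyclohexanone 6 + ethynylmagnesium bromide 7 (1,2‑addition, acetylation, syn‑dehydration, acetonide removal).
4. 6 ⇒ enol ether 5 by Ferrier carbocyclisation: the only ring, the cyclohexane, is formed here from the pyranose, and the aldol sets the acetate‑bearing carbon.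
5. 5 ⇒ methyl α‑D‑galactopyranoside 1, whose C‑2, C‑3 and C‑4 become the OMe carbon and the two diol carbons of 16.

Assumption: boronate 12 and the THF solution of ethynylmagnesium bromide 7 are bought as such.

**Route**

Step 1
Reactants: 1 methyl α‑D‑galactopyranoside
Product: 2 methyl 6‑deoxy‑6‑iodo‑α‑D‑galactopyranoside
Conditions: PPh3, I2, imidazole, THF, reflux
Reagents that add atoms: iodine, II
Why: Garegg–Samuelsson (Appel‑type) iodination, in which the iodophosphonium reagent activates only the unhindered primary 6‑OH and iodide displaces it by SN2 without touching a stereocentre.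

Step 2
Reactants: 2 methyl 6‑deoxy‑6‑iodo‑α‑D‑galactopyranoside
Product: 3 methyl 6‑deoxy‑6‑iodo‑3,4‑O‑isopropylidene‑α‑D‑galactopyranoside
Conditions: 2,2‑dimethoxypropane, CSA (cat.), acetone, rt; Et3N quench
Reagents that add atoms: 2,2‑dimethoxypropane, COC(C)(C)OC
Why: Acid‑catalysed transacetalisation closes a dioxolane only across the cis‑3,4‑diol and leaves the trans‑disposed 2‑OH free, with no stereocentre changed.

Step 3
Reactants: 3 methyl 6‑deoxy‑6‑iodo‑3,4‑O‑isopropylidene‑α‑D‑galactopyranoside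
Product: 5 methyl 6‑deoxy‑3,4‑O‑isopropylidene‑2‑O‑methyl‑β‑L‑arabino‑hex‑5‑enopyranoside, via 2‑O‑methyl 6‑iodide 4 (not isolated)
Conditions: NaH (4 equiv), MeI (1.3 equiv), DMF, 0 °C, then rt, 12 h
Reagents that add atoms: iodomethane, CI
Why: Williamson etherification of the only free hydroxyl (O‑2) is followed in the same pot by NaH‑induced E2 dehydroiodination across C5–C6 to the exocyclic enol ether, so C‑2, C‑3 and C‑4 keep the galacto configuration while C‑5 becomes sp2.

Step 4
Reactants: 5 methyl 6‑deoxy‑3,4‑O‑isopropylidene‑2‑O‑methyl‑β‑L‑arabino‑hex‑5‑enopyranoside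
Product: 6 (2R,3R,4S,5S)‑5‑hydroxy‑2,3‑(isopropylidenedioxy)‑4‑methoxycyclohexan‑1‑one
Conditions: Hg(OCOCF3)2 (5 mol%), acetone/H2O 2:1, rt
Reagents that add atoms: water, O
Why: Ferrier carbocyclisation, in which hydroxymercuration of the enol ether and loss of methanol unmask a 5‑keto‑aldehyde whose mercury enolate closes the cyclohexanone by an intramolecular aldol; the chair‑like transition state usual for this reaction places the new hydroxyl trans to the oxygen at sugar C‑3 and hence cis to the adjacent OMe, so the new stereocentre is set by the galactose‑derived centres.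

Step 5
Reactants: 6 (2R,3R,4S,5S)‑5‑hydroxy‑2,3‑(isopropylidenedioxy)‑4‑methoxycyclohexan‑1‑one, 7 ethynylmagnesium bromide
Product: 8 (1R,2R,3R,4S,5S)‑1‑ethynyl‑2,3‑(isopropylidenedioxy)‑4‑methoxycyclohexane‑1,5‑diol
Conditions: 7 (3 equiv), THF, −40 → 0 °C; aq NH4Cl
Reagents that add atoms: none
Why: Grignard 1,2‑addition to the ketone, with the nucleophile expected to enter anti to the α‑dioxolane oxygen on the convex face (polar Felkin–Anh control), so the tertiary hydroxyl is cis to the acetonide; this centre is removed in step 7 but its configuration directs that elimination.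

Step 6
Reactants: 8 (1R,2R,3R,4S,5S)‑1‑ethynyl‑2,3‑(isopropylidenedioxy)‑4‑methoxycyclohexane‑1,5‑diol
Product: 9 (1S,2S,3R,4R,5R)‑5‑ethynyl‑5‑hydroxy‑3,4‑(isopropylidenedioxy)‑2‑methoxycyclohexyl acetate
Conditions: Ac2O, pyridine, CH2Cl2, 0 °C → rt (no DMAP)
Reagents that add atoms: acetic anhydride, CC(=O)OC(C)=O
Why: Chemoselective acylation, the secondary hydroxyl being acetylated while the hindered tertiary propargylic hydroxyl stays free, with no stereocentre affected.

Step 7
Reactants: 9 (1S,2S,3R,4R,5R)‑5‑ethynyl‑5‑hydroxy‑3,4‑(isopropylidenedioxy)‑2‑methoxycyclohexyl acetate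
Product: 10 (1S,4S,5S,6S)‑3‑ethynyl‑4,5‑(isopropylidenedioxy)‑6‑methoxycyclohex‑2‑en‑1‑yl acetate
Conditions: Burgess reagent (2 equiv), toluene, 60 °C
Reagents that add atoms: none
Why: Burgess dehydration, a syn (Ei) elimination of the tertiary sulfamate ester in which the hydrogen on the acetonide carbon is trans to the leaving group and out of reach, so the cis hydrogen of the CH2 group is removed and the conjugated enyne forms regioselectively with the allylic acetate stereocentre intact.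

Step 8
Reactants: 10 (1S,4S,5S,6S)‑3‑ethynyl‑4,5‑(isopropylidenedioxy)‑6‑methoxycyclohex‑2‑en‑1‑yl acetate
Product: 11 (1S,4S,5S,6R)‑3‑ethynyl‑4,5‑dihydroxy‑6‑methoxycyclohex‑2‑en‑1‑yl acetate
Conditions: AcOH/H2O 4:1, 60 °C
Reagents that add atoms: none
Why: Acid‑catalysed acetal hydrolysis frees the cis‑diol before the acid‑sensitive side chain is attached; acetate, methyl ether and terminal enyne tolerate warm aqueous acetic acid, and acyl migration is disfavoured because the neighbouring oxygen is methylated and the 1,3‑related hydroxyl is trans.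

Step 9
Reactants: 12 (E)‑2‑methyl‑4‑(4,4,5,5‑tetramethyl‑1,3,2‑dioxaborolan‑2‑yl)but‑3‑en‑2‑ol, 13 2,3‑dibromoprop‑1‑ene
Product: 14 (3E)‑6‑bromo‑2‑methylhepta‑3,6‑dien‑2‑ol
Conditions: Pd(PPh3)4 (3 mol%), K3PO4, THF/H2O 10:1, 45 °C; 13 in 2.5‑fold excess
Reagents that add atoms: none
Why: Suzuki–Miyaura allyl–alkenyl coupling, in which Pd(0) inserts much faster into the allylic than the vinylic C–Br bond of 13 to give a 2‑bromo‑π‑allyl complex with equivalent termini, and transmetalation with retention of the E‑alkene followed by reductive elimination gives the skipped diene.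

Step 10
Reactants: 14 (3E)‑6‑bromo‑2‑methylhepta‑3,6‑dien‑2‑ol
Product: 15 (3E)‑6‑iodo‑2‑methylhepta‑3,6‑dien‑2‑ol
Conditions: NaI (2 equiv), CuI (5 mol%), N,N′‑dimethylethylenediamine (10 mol%), 1,4‑dioxane, 110 °C
Reagents that add atoms: sodium iodide, [Na+].[I-]
Why: Copper‑catalysed vinylic Finkelstein halogen exchange, driven by precipitation of NaBr, converts the alkenyl bromide into the more easily reduced alkenyl iodide without touching the E‑alkene or the tertiary alcohol.

Step 11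
Reactants: 11 (1S,4S,5S,6R)‑3‑ethynyl‑4,5‑dihydroxy‑6‑methoxycyclohex‑2‑en‑1‑yl acetate, 15 (3E)‑6‑iodo‑2‑methylhepta‑3,6‑dien‑2‑ol
Product: 16 (1S,4S,5S,6R)‑4,5‑dihydroxy‑3‑[(5E)‑7‑hydroxy‑7‑methyl‑3‑methylideneoct‑5‑en‑1‑yn‑1‑yl]‑6‑methoxycyclohex‑2‑en‑1‑yl acetate
Conditions: CuCl (10 mol%), 4,4′,4″‑tri‑tert‑butyl‑2,2′:6′,2″‑terpyridine (12 mol%), K2CO3 (1.5 equiv), degassed MeCN, 450 nm LEDs, 25 °C; 15 (1.5 equiv)
Reagents that add atoms: none
Why: Proposed new method: the terpyridine‑bound copper(I) acetylide formed in situ from enyne 11 is the visible‑light chromophore, and its long‑lived, strongly reducing excited state (about −2 V vs SCE) transfers an electron to the C–I bond of the non‑activated 2‑iodo‑1‑alkene 15 with loss of iodide; the σ‑alkenyl radical is captured by the copper(II) acetylide to a Cu(III)(alkenyl)(alkynyl) species that reductively eliminates the C(sp2)–C(sp) bond and returns Cu(I), creating no stereocentre and leaving the ring centres and the allylic acetate untouched under these Pd‑free, methanol‑free, room‑temperature conditions; the closest known reaction type is the visible‑light copper‑catalysed Sonogashira‑type coupling of aryl and alkyl iodides with terminal alkynes, which to my knowledge has not been shown for non‑activated alkenyl iodides or enyne‑derived acetylides.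

**Compound list**
1 | methyl α‑D‑galactopyranoside | CO[C@@H]1[C@H](O)[C@@H](O)[C@@H](O)[C@@H](CO)O1 | starting material
2 | methyl 6‑deoxy‑6‑iodo‑α‑D‑galactopyranoside | CO[C@@H]1[C@H](O)[C@@H](O)[C@@H](O)[C@@H](CI)O1 | intermediate
3 | methyl 6‑deoxy‑6‑iodo‑3,4‑O‑isopropylidene‑α‑D‑galactopyranoside | CO[C@@H]1[C@H](O)[C@H]2OC(C)(C)O[C@H]2[C@@H](CI)O1 | intermediate
4 | methyl 6‑deoxy‑6‑iodo‑3,4‑O‑isopropylidene‑2‑O‑methyl‑α‑D‑galactopyranoside | CO[C@@H]1[C@H](OC)[C@H]2OC(C)(C)O[C@H]2[C@@H](CI)O1 | intermediate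
5 | methyl 6‑deoxy‑3,4‑O‑isopropylidene‑2‑O‑methyl‑β‑L‑arabino‑hex‑5‑enopyranoside | CO[C@@H]1[C@H](OC)[C@H]2OC(C)(C)O[C@H]2C(=C)O1 | intermediate
6 | (2R,3R,4S,5S)‑5‑hydroxy‑2,3‑(isopropylidenedioxy)‑4‑methoxycyclohexan‑1‑one (OH cis to OMe, both trans to the dioxolane oxygens) | O[C@@H]1[C@H](OC)[C@H]2OC(C)(C)O[C@H]2C(=O)C1 | intermediate
7 | ethynylmagnesium bromide | C#C[Mg]Br | starting material
8 | (1R,2R,3R,4S,5S)‑1‑ethynyl‑2,3‑(isopropylidenedioxy)‑4‑methoxycyclohexane‑1,5‑diol (tertiary OH cis to the dioxolane) | O[C@@H]1[C@H](OC)[C@H]2OC(C)(C)O[C@H]2[C@](O)(C#C)C1 | intermediate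
9 | (1S,2S,3R,4R,5R)‑5‑ethynyl‑5‑hydroxy‑3,4‑(isopropylidenedioxy)‑2‑methoxycyclohexyl acetate | CC(=O)O[C@@H]1[C@H](OC)[C@H]2OC(C)(C)O[C@H]2[C@](O)(C#C)C1 | intermediate
10 | (1S,4S,5S,6S)‑3‑ethynyl‑4,5‑(isopropylidenedioxy)‑6‑methoxycyclohex‑2‑en‑1‑yl acetate | CC(=O)O[C@@H]1[C@H](OC)[C@H]2OC(C)(C)O[C@H]2C(C#C)=C1 | intermediate
11 | (1S,4S,5S,6R)‑3‑ethynyl‑4,5‑dihydroxy‑6‑methoxycyclohex‑2‑en‑1‑yl acetate | CC(=O)O[C@@H]1[C@H](OC)[C@@H](O)[C@@H](O)C(C#C)=C1 | intermediate
12 | (E)‑2‑methyl‑4‑(4,4,5,5‑tetramethyl‑1,3,2‑dioxaborolan‑2‑yl)but‑3‑en‑2‑ol | CC(C)(O)/C=C/B1OC(C)(C)C(C)(C)O1 | starting material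
13 | 2,3‑dibromoprop‑1‑ene | C=C(Br)CBr | starting material
14 | (3E)‑6‑bromo‑2‑methylhepta‑3,6‑dien‑2‑ol | CC(C)(O)/C=C/CC(Br)=C | intermediate
15 | (3E)‑6‑iodo‑2‑methylhepta‑3,6‑dien‑2‑ol | CC(C)(O)/C=C/CC(I)=C | intermediate
16 | (1S,4S,5S,6R)‑4,5‑dihydroxy‑3‑[(5E)‑7‑hydroxy‑7‑methyl‑3‑methylideneoct‑5‑en‑1‑yn‑1‑yl]‑6‑methoxycyclohex‑2‑en‑1‑yl acetate (CNP0546270.2) | C=C(C#CC1=C[C@H](OC(C)=O)[C@H](OC)[C@@H](O)[C@H]1O)C/C=C/C(C)(C)O | target

**Step count and risks**
Total steps: 11. Longest linear sequence: 9 (steps 1–8 and 11, from 1).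

The three steps most likely to fail:

Step 11, the proposed photochemical coupling. The excited copper acetylide may not reduce the alkenyl iodide efficiently, or the alkenyl radical may be lost to hydrogen abstraction or Glaser‑type dimerisation. The fallback uses known chemistry and builds the ring–alkyne bond by carbonyl addition instead of cross‑coupling. It sets out from 14 and 6 and comes back at 16.
- Bromide 14 is silylated (TESOTf, 2,6‑lutidine) to (E)‑6‑bromo‑2‑methyl‑2‑(triethylsilyloxy)hepta‑3,6‑diene F7.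
- Thermal Sonogashira coupling with ethynyltrimethylsilane (Pd(PPh3)2Cl2, CuI, Et3N, 50 °C) gives the silylated enyne F8.
- K2CO3/MeOH gives the terminal enyne (E)‑7‑methyl‑3‑methylidene‑7‑(triethylsilyloxy)oct‑5‑en‑1‑yne F9.
- Its lithium acetylide (n‑BuLi, THF, −78 °C, 2.5 equiv) adds to ketone 6 to give the tertiary propargylic alcohol F10.
- Ac2O/pyridine gives the secondary acetate F11.
- Burgess dehydration, as in step 7, gives the fully protected target F12.
- AcOH/H2O/THF at 45–60 °C removes the TES ether and the acetonide to give 16. The tertiary allylic alcohol is exposed to acid here, which the main route avoids.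

Step 4, the Ferrier carbocyclisation. The diastereoselectivity at the new carbinol is only precedented by analogy for a 3,4‑acetonide, and the acetonide must survive the aqueous Hg(II) conditions. The fallback sets the carbinol configuration by SN2 inversion instead of by the aldol. It sets out from 5 and comes back at 9.
- If the aldol gives mainly or partly the hydroxyl‑epimeric ketone, the trans (OH/OMe) ketol F1, it is carried on.
- Ethynylmagnesium bromide adds as in step 5 to give the epimeric ethynyl diol F2.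
- A Mitsunobu reaction (AcOH, PPh3, DIAD, THF, 0 °C → rt) installs the acetate with inversion at the secondary carbinol and delivers 9 directly.

Step 7, the Burgess dehydration. If the Grignard addition in step 5 is less face‑selective than expected, the minor tertiary epimer can eliminate towards the acetonide carbon and give the enol‑ether regioisomer. The fallback fixes the alkene position through a kinetic enol triflate and makes the ring–alkyne bond by conventional cross‑coupling. It sets out from 6 and comes back at 10.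
- Ketone 6 is silylated (TESOTf, 2,6‑lutidine) to the 5‑O‑triethylsilyl ketone F3.
- KHMDS and Comins' reagent (THF, −78 °C) deprotonate the CH2 group kinetically and give the enol triflate F4.
- Pd(PPh3)2Cl2/CuI/Et3N with ethynyltrimethylsilane gives the bis‑silylated enyne F5.
- TBAF in THF removes both silyl groups to give the hydroxy enyne F6.
- Ac2O/pyridine gives 10.

**Further compounds**
F1 | step 4 | (2R,3R,4S,5R)‑5‑hydroxy‑2,3‑(isopropylidenedioxy)‑4‑methoxycyclohexan‑1‑one (C‑5 epimer of 6) | O[C@H]1[C@H](OC)[C@H]2OC(C)(C)O[C@H]2C(=O)C1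
F2 | step 4 | (1R,2R,3R,4S,5R)‑1‑ethynyl‑2,3‑(isopropylidenedioxy)‑4‑methoxycyclohexane‑1,5‑diol (C‑5 epimer of 8) | O[C@H]1[C@H](OC)[C@H]2OC(C)(C)O[C@H]2[C@](O)(C#C)C1
F3 | step 7 | 5‑O‑triethylsilyl ether of ketone 6 | CC[Si](CC)(CC)O[C@@H]1[C@H](OC)[C@H]2OC(C)(C)O[C@H]2C(=O)C1
F4 | step 7 | enol triflate of F3 (C=C towards the CH2 carbon) | CC[Si](CC)(CC)O[C@@H]1[C@H](OC)[C@H]2OC(C)(C)O[C@H]2C(OS(=O)(=O)C(F)(F)F)=C1
F5 | step 7 | (trimethylsilyl)ethynyl cyclohexene with 1‑O‑TES, 6‑OMe and 4,5‑acetonide | CC[Si](CC)(CC)O[C@@H]1[C@H](OC)[C@H]2OC(C)(C)O[C@H]2C(C#C[Si](C)(C)C)=C1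
F6 | step 7 | (1S,4S,5S,6S)‑3‑ethynyl‑4,5‑(isopropylidenedioxy)‑6‑methoxycyclohex‑2‑en‑1‑ol | O[C@@H]1[C@H](OC)[C@H]2OC(C)(C)O[C@H]2C(C#C)=C1
F7 | step 11 | (E)‑6‑bromo‑2‑methyl‑2‑(triethylsilyloxy)hepta‑3,6‑diene | CC[Si](CC)(CC)OC(C)(C)/C=C/CC(Br)=C
F8 | step 11 | (E)‑trimethyl[7‑methyl‑3‑methylidene‑7‑(triethylsilyloxy)oct‑5‑en‑1‑yn‑1‑yl]silane | CC[Si](CC)(CC)OC(C)(C)/C=C/CC(=C)C#C[Si](C)(C)C
F9 | step 11 | (E)‑7‑methyl‑3‑methylidene‑7‑(triethylsilyloxy)oct‑5‑en‑1‑yne | CC[Si](CC)(CC)OC(C)(C)/C=C/CC(=C)C#C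
F10 | step 11 | adduct of the acetylide of F9 with ketone 6 (tertiary OH cis to the dioxolane) | O[C@@H]1[C@H](OC)[C@H]2OC(C)(C)O[C@H]2[C@](O)(C#CC(=C)C/C=C/C(C)(C)O[Si](CC)(CC)CC)C1
F11 | step 11 | secondary acetate of F10 | CC(=O)O[C@@H]1[C@H](OC)[C@H]2OC(C)(C)O[C@H]2[C@](O)(C#CC(=C)C/C=C/C(C)(C)O[Si](CC)(CC)CC)C1
F12 | step 11 | 4,5‑O‑isopropylidene 7′‑O‑triethylsilyl derivative of 16 | CC(=O)O[C@@H]1[C@H](OC)[C@H]2OC(C)(C)O[C@H]2C(C#CC(=C)C/C=C/C(C)(C)O[Si](CC)(CC)CC)=C1
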